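## Retrosynthetic overview

1. Target 22 ⇐ one-pot acidolysis of three acid-labile groups ⇐ acylation of the 3β-alcohol 15 with (Z)-4-acetoxy-2-methylbut-2-enoic acid 19 (from 3-methylfuran-2(5H)-one).
2. 15 ⇐ 3α-alcohol 13 (oxidation, then hydride return from the α face) ⇐ key step: the C4–C(α-acrylate) bond, made by coupling the C4 radical from epoxide 10 (titanocene opening, nickel capture) with 2-bromoacrylate 12.
3. 10 ⇐ bridged iodolactone 6: lactol/Wittig gives the C1 vinyl group and the freed C3 alkoxide closes the epoxide; the C6 side chain comes from alkoxymethyl-lithium addition and methylenation ⇐ anhydride 4.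
4. 4 ⇐ catalytic asymmetric endo Diels–Alder of citraconic anhydride with (E)-1-silyloxybutadiene. This is the only carbocycle and is formed first (C1, C5, C6 set); the anhydride, lactone and epoxide rings are temporary and are opened in that order.

Convention: ring carbons are C1–C6 in every cyclohexane compound (C1 quaternary C with CH3; C2 CH2; C3 the carbon that ends up esterified; C4 the carbon that ends up carrying the acrylic acid; C5 the carbinol carbon; C6 the carbon carrying the three-carbon alkenyl unit). With the ring flat and C1→C6 clockwise, β is toward the viewer and α away. Target: 1β-CH3, 1α-vinyl, 3β-acyloxy, 4β-(1-carboxyvinyl), 5α-OH, 6α-(3-hydroxyprop-1-en-2-yl).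

Assumption: the (S)-configured catalyst of step 2 is taken to give 4 in the drawn absolute sense; if it gives the mirror image, its (R)-antipode is used with no other change.

## Route

Step 1
Reactants: 1 crotonaldehyde [(E)-but-2-enal]
Product: 2 (E)-1-(triethylsilyloxy)buta-1,3-diene
Conditions: Et3SiOTf, Et3N, Et2O, 0 °C to rt
Reagents that add atoms: triethylsilyl trifluoromethanesulfonate, CC[Si](CC)(CC)OS(=O)(=O)C(F)(F)F
Why: Silyl dienol ether formation (O-silylation of the enal, then γ-deprotonation by Et3N) gives the conjugated (E)-silyloxydiene, and no stereocenter is formed.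

Step 2
Reactants: 2 (E)-1-(triethylsilyloxy)buta-1,3-diene; 3 citraconic anhydride (3-methylfuran-2,5-dione)
Product: 4 endo anhydride adduct 3a-methyl-7-(triethylsilyloxy)-3a,4,7,7a-tetrahydro-2-benzofuran-1,3-dione (1β-CH3; carbonyl carbons on C1 and C6 both α; 5α-OSiEt3; C3=C4)
Conditions: (S)-B-(o-tolyl) oxazaborolidine from α,α-diphenylprolinol activated by AlBr3 (10 mol%), CH2Cl2, −78 °C
Reagents that add atoms: none
Why: Proposed new method: the AlBr3-activated chiral oxazaborolidine should bind the less hindered anhydride carbonyl (next to the vinylic C–H), so that in this normal-demand Diels–Alder reaction the nucleophilic CH2 terminus of the diene bonds to the methyl-bearing carbon and the silyloxy terminus to the CH carbon, the endo transition state puts the silyloxy group cis to the anhydride (C1, C5 and C6 set together), and the catalyst shields one face; the closest known reactions are the oxazaborolidinium-catalysed Diels–Alder reactions of maleimides and quinones with 1-silyloxydienes.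

Step 3
Reactants: 4 endo anhydride adduct
Product: 6 keto iodolactone (C1 carboxyl lactonised onto the 3α-oxygen; 4β-iodo; 5α-OSiEt3; 6α-[(4-methoxybenzyloxy)acetyl]; 1β-CH3), via lithium keto carboxylate 5 (not isolated)
Conditions: 4-MeOC6H4CH2OCH2SnBu3, n-BuLi, THF, −78 °C; add 4, −78 °C; then aq. NaHCO3, I2, KI, THF/H2O, 0 °C
Reagents that add atoms: tributyl{[(4-methoxyphenyl)methoxy]methyl}stannane, CCCC[Sn](CCCC)(CCCC)COCc1ccc(OC)cc1; iodine, II
Why: Acyl substitution of the cyclic anhydride by a Still-type α-alkoxy organolithium at the less hindered carbonyl (on tertiary C6, not quaternary C1) gives keto carboxylate 5, whose α-face carboxylate then attacks C3 anti to a β-iodonium in an iodolactonisation (γ-lactone, iodine on C4 next to the electron-withdrawing C5–O), fixing C3–O α and C4–I β.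

Step 4
Reactants: 6 keto iodolactone
Product: 7 methylenated iodolactone (as 6 but 6α-[3-(4-methoxybenzyloxy)prop-1-en-2-yl])
Conditions: Cp2Ti(μ-Cl)(μ-CH2)AlMe2 (1.1 equiv), pyridine, THF/toluene, −40 to 0 °C
Reagents that add atoms: μ-chloro-μ-methylene-bis(cyclopentadienyl)titanium dimethylaluminium, C[Al-]1(C)C[Ti]([Cl+]1)(C1C=CC=C1)C1C=CC=C1
Why: Titanium-carbene carbonyl methylenation is non-basic and takes the ketone much faster than the lactone at low temperature, so the epimerisable C6 centre and the β-silyloxy ketone are untouched and no stereocenter is created.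

Step 5
Reactants: 7 methylenated iodolactone
Product: 10 C3,C4 α-epoxide (1α-vinyl; 1β-CH3; 5α-OSiEt3; 6α-[3-(4-methoxybenzyloxy)prop-1-en-2-yl]), via lactol 8 (not isolated), via potassium iodo alkoxide 9 (not isolated)
Conditions: i-Bu2AlH, CH2Cl2, −78 °C; then Ph3P=CH2 (from Ph3PCH3Br, KOt-Bu), THF, −78 °C to rt
Reagents that add atoms: methyltriphenylphosphonium bromide, C[P+](c1ccccc1)(c1ccccc1)c1ccccc1.[Br-]
Why: Partial lactone reduction to the lactol, Wittig methylenation of its open hydroxy-aldehyde form to the C1 vinyl group, and intramolecular SN2 displacement of the trans C4 iodide by the freed C3 alkoxide give the α-epoxide stereospecifically.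

Step 6
Reactants: 11 2,3-dibromopropanoyl chloride
Product: 12 4-methoxybenzyl 2-bromoprop-2-enoate
Conditions: 4-MeOC6H4CH2OH, Et3N (2.2 equiv), CH2Cl2, 0 °C to rt
Reagents that add atoms: 4-methoxybenzyl alcohol, COc1ccc(CO)cc1
Why: Esterification of the acid chloride followed by E2 loss of HBr from the 2,3-dibromo ester gives the 2-bromoacrylate, with no stereocenter involved.

Step 7
Reactants: 10 C3,C4 α-epoxide; 12 4-methoxybenzyl 2-bromoprop-2-enoate
Product: 13 3α-hydroxy acrylate (3α-OH; 4β-[1-(4-methoxybenzyloxycarbonyl)vinyl]; other groups as in 10)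
Conditions: NiCl2(MeOCH2CH2OMe) (10 mol%), 2,2′-bipyridine (10 mol%), Cp2TiCl2 (20 mol%), Mn powder, Et3N·HCl, DMPU, rt, slow addition of 12
Reagents that add atoms: none
Why: Proposed new method: Cp2TiCl (trivalent titanium, from Cp2TiCl2 and Mn) should open the epoxide homolytically at C4–O, which leaves the bulky titanoxy group on C3 away from the C5 silyl ether, and the C4 radical is then captured on its β face (anti to both the C3 titanoxy and the C5 silyloxy groups) by the alkenylnickel bromide formed from 12, with reductive elimination forging the C4–C(sp2) bond; the closest known reaction is the titanocene/nickel co-catalysed cross-electrophile coupling of epoxides with aryl and vinyl halides.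

Step 8
Reactants: 13 3α-hydroxy acrylate
Product: 14 3-ketone (C3 carbonyl; 4β side chain retained)
Conditions: Dess–Martin periodinane, NaHCO3, CH2Cl2, 0 °C; used at once
Reagents that add atoms: none
Why: Dess–Martin oxidation under buffered non-basic conditions converts the 3α-carbinol to the ketone without enolising the now acidic C4–H, so C4 keeps its configuration.

Step 9
Reactants: 14 3-ketone
Product: 15 3β-hydroxy acrylate (3β-OH cis to the 4β side chain)
Conditions: LiAlH(Ot-Bu)3, THF, −78 °C; pH 7 buffer quench at −78 °C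
Reagents that add atoms: none
Why: In this substrate-controlled ketone reduction the bulky hydride adds to the α face, away from the adjacent 4β side chain and the axial 1β-methyl (1,3-diaxial), giving the 3β axial alcohol, and the cold neutral quench prevents lactonisation onto the ester.

Step 10
Reactants: 16 3-methylfuran-2(5H)-one
Product: 19 (Z)-4-acetoxy-2-methylbut-2-enoic acid, via potassium hydroxy carboxylate 17 (not isolated), via dipotassium alkoxide carboxylate 18 (not isolated)
Conditions: KOH (1.0 equiv), H2O/THF, rt; concentrate and dry; KN(SiMe3)2 (1.0 equiv), DMF, −40 °C; Ac2O (1.0 equiv); cold aq. KHSO4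
Reagents that add atoms: potassium hydroxide, [K+].[OH-]; acetic anhydride, CC(=O)OC(C)=O
Why: Saponification of the butenolide keeps the (Z)-alkene that the ring enforced, and in dianion 18 the alkoxide is acetylated much faster than the carboxylate, so the hydroxyl is capped before any mixed anhydride can re-close the lactone.

Step 11
Reactants: 15 3β-hydroxy acrylate; 19 (Z)-4-acetoxy-2-methylbut-2-enoic acid
Product: 21 protected ester (3β-[(Z)-4-acetoxy-2-methylbut-2-enoyloxy]; other groups as in 15), via mixed anhydride 20 (not isolated)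
Conditions: 19, 2,4,6-Cl3C6H2COCl, Et3N, toluene, rt; then 15, toluene, 70 °C
Reagents that add atoms: none
Why: Yamaguchi esterification through the aroyl mixed anhydride, run without a nucleophilic catalyst, acylates the 3β-alcohol at the less hindered enoyl carbonyl and avoids the conjugate-addition pathway that isomerises (Z)-2-methylbut-2-enoates, with no stereocenter changed.

Step 12
Reactants: 21 protected ester
Product: 22 target, 2-[(1S,2R,3S,4S,6R)-6-{[(2Z)-4-acetoxy-2-methylbut-2-enoyl]oxy}-4-ethenyl-2-hydroxy-3-(3-hydroxyprop-1-en-2-yl)-4-methylcyclohexyl]prop-2-enoic acid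
Conditions: CF3CO2H/CH2Cl2 (1:9), anisole, 0 °C; aq. NaHCO3 work-up, then acidify to pH 4
Reagents that add atoms: none
Why: Acidolysis with a cation scavenger cleaves the 4-methoxybenzyl ether, the 4-methoxybenzyl ester and the triethylsilyl ether in one operation, while the acetate, the enoate and the alkenes (deactivated by allylic oxygen or carbonyl) survive and no stereocenter is affected.

## Compound list

1 | crotonaldehyde, (E)-but-2-enal | C/C=C/C=O | starting material
2 | (E)-1-(triethylsilyloxy)buta-1,3-diene | C=C/C=C/O[Si](CC)(CC)CC | intermediate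
3 | citraconic anhydride, 3-methylfuran-2,5-dione | CC1=CC(=O)OC1=O | starting material
4 | endo Diels–Alder adduct, 3a-methyl-7-(triethylsilyloxy)-3a,4,7,7a-tetrahydro-2-benzofuran-1,3-dione; 1β-CH3, anhydride carbons on C1 and C6 α, 5α-OSiEt3, C3=C4 | O=C2[C@]1(C)CC=C[C@H](O[Si](CC)(CC)CC)[C@@H]1C(=O)O2 | intermediate
5 | lithium keto carboxylate; 1α-CO2Li, 1β-CH3, 5α-OSiEt3, 6α-C(=O)CH2O-(4-methoxybenzyl), C3=C4 | [Li+].[O-]C(=O)[C@]1(C)CC=C[C@H](O[Si](CC)(CC)CC)[C@@H]1C(=O)COCc1ccc(OC)cc1 | intermediate
6 | keto iodolactone (6-oxabicyclo[3.2.1]octan-7-one core); C1 carboxyl lactonised onto 3α-O, 4β-I, 5α-OSiEt3, 6α-C(=O)CH2O-(4-methoxybenzyl), 1β-CH3 | O=C2[C@]1(C)C[C@H](O2)[C@@H](I)[C@H](O[Si](CC)(CC)CC)[C@@H]1C(=O)COCc1ccc(OC)cc1 | intermediate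
7 | methylenated iodolactone; as 6 with 6α-C(=CH2)CH2O-(4-methoxybenzyl) | O=C2[C@]1(C)C[C@H](O2)[C@@H](I)[C@H](O[Si](CC)(CC)CC)[C@@H]1C(=C)COCc1ccc(OC)cc1 | intermediate
8 | lactol from 7 (bridged hemiacetal, both anomers) | OC2[C@]1(C)C[C@H](O2)[C@@H](I)[C@H](O[Si](CC)(CC)CC)[C@@H]1C(=C)COCc1ccc(OC)cc1 | intermediate
9 | potassium iodo alkoxide; 1α-vinyl, 3α-OK, 4β-I | C=C[C@]1(C)C[C@H]([O-])[C@@H](I)[C@H](O[Si](CC)(CC)CC)[C@@H]1C(=C)COCc1ccc(OC)cc1.[K+] | intermediate
10 | C3,C4 α-epoxide; 1α-vinyl, 1β-CH3, 5α-OSiEt3, 6α-C(=CH2)CH2O-(4-methoxybenzyl) | C=C[C@]1(C)C[C@@H]2O[C@@H]2[C@H](O[Si](CC)(CC)CC)[C@@H]1C(=C)COCc1ccc(OC)cc1 | intermediate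
11 | 2,3-dibromopropanoyl chloride | BrCC(Br)C(Cl)=O | starting material
12 | 4-methoxybenzyl 2-bromoprop-2-enoate | C=C(Br)C(=O)OCc1ccc(OC)cc1 | intermediate
13 | 3α-hydroxy acrylate; 3α-OH, 4β-C(=CH2)CO2-(4-methoxybenzyl), rest as 10 | C=C[C@]1(C)C[C@H](O)[C@@H](C(=C)C(=O)OCc2ccc(OC)cc2)[C@H](O[Si](CC)(CC)CC)[C@@H]1C(=C)COCc1ccc(OC)cc1 | intermediate
14 | 3-ketone | C=C[C@]1(C)CC(=O)[C@@H](C(=C)C(=O)OCc2ccc(OC)cc2)[C@H](O[Si](CC)(CC)CC)[C@@H]1C(=C)COCc1ccc(OC)cc1 | intermediate
15 | 3β-hydroxy acrylate; 3β-OH cis to the 4β side chain | C=C[C@]1(C)C[C@@H](O)[C@@H](C(=C)C(=O)OCc2ccc(OC)cc2)[C@H](O[Si](CC)(CC)CC)[C@@H]1C(=C)COCc1ccc(OC)cc1 | intermediate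
16 | 3-methylfuran-2(5H)-one | CC1=CCOC1=O | starting material
17 | potassium (Z)-4-hydroxy-2-methylbut-2-enoate | [K+].[O-]C(=O)/C(C)=C\CO | intermediate
18 | dipotassium (Z)-2-methyl-4-oxidobut-2-enoate | [K+].[K+].[O-]C(=O)/C(C)=C\C[O-] | intermediate
19 | (Z)-4-acetoxy-2-methylbut-2-enoic acid | OC(=O)/C(C)=C\COC(C)=O | intermediate
20 | (Z)-4-acetoxy-2-methylbut-2-enoic 2,4,6-trichlorobenzoic anhydride | Clc1cc(Cl)cc(Cl)c1C(=O)OC(=O)/C(C)=C\COC(C)=O | intermediate
21 | protected ester; 3β-(Z)-4-acetoxy-2-methylbut-2-enoyloxy, 4β-C(=CH2)CO2-(4-methoxybenzyl), 5α-OSiEt3, 6α-C(=CH2)CH2O-(4-methoxybenzyl) | C=C[C@]1(C)C[C@@H](OC(=O)/C(C)=C\COC(C)=O)[C@@H](C(=C)C(=O)OCc2ccc(OC)cc2)[C@H](O[Si](CC)(CC)CC)[C@@H]1C(=C)COCc1ccc(OC)cc1 | intermediate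
22 | target acid | C=C[C@]1(C)C[C@@H](OC(=O)/C(C)=C\COC(C)=O)[C@@H](C(=C)C(=O)O)[C@H](O)[C@@H]1C(=C)CO | target

## Step count and weak points

Total step count: 12. Longest linear sequence: 10 steps (steps 1, 2, 3, 4, 5, 7, 8, 9, 11, 12).

Most likely to fail, first: step 7, the radical/nickel coupling. The nucleophilic C4 radical may add to the CH2 terminus of 12 instead of being captured by nickel, and the epoxide may open at the other C–O bond. The fallback keeps a radical C4–C bond formation but uses a position-defined radical and a non-acceptor trap. It sets out from 7: (Bu3Sn)2, hν and trimethyl[(phenylsulfonyl)ethynyl]silane give, by radical alkynylation on the exo β face of the rigid bicycle, the alkynyl lactone F4. i-Bu2AlH and then Ph3P=CH2 give the vinyl carbinol F5. K2CO3 in MeOH gives the terminal alkyne F6. Markovnikov hydroalkoxycarbonylation (Pd(OAc)2, 2-pyridyldiphenylphosphine, MeSO3H, CO, 4-methoxybenzyl alcohol) returns to the route at 13.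

Second: step 2, where rate, regiocontrol or enantiocontrol of the catalysed cycloaddition of an anhydride may be poor. The fallback replaces asymmetric catalysis by classical resolution. It sets out from 2 and 3: heating in toluene at 60 °C without catalyst gives the racemic endo anhydride F1. The alkoxymethyl-lithium addition of step 3 with an acidic work-up gives the racemic keto acid F2. Crystallisation with 1-phenylethylamine of the appropriate hand gives the ammonium salt F3 of the needed enantiomer. Acidification followed by I2/NaHCO3 returns to the route at 6.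

Third: step 9, where the labile β,γ-unsaturated ketone may isomerise, the facial selectivity may be low, or the product may lactonise. The fallback replaces steric control by hydroxyl-directed hydride delivery. It sets out from 14: HF·pyridine gives the β-hydroxy ketone F7. Me4NBH(OAc)3 in MeCN/AcOH at −40 °C delivers hydride intramolecularly from the 5α-oxygen and gives the anti diol F8 (3β-OH, 5α-OH). Mixed anhydride 20 acylates the less hindered 3β-hydroxyl to give the ester F9. The conditions of step 12 then return to the route at 22.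

## Further compounds

F1 | step 2 | racemic 4 (1:1 mixture of 4 and its mirror image) | O=C2[C@]1(C)CC=C[C@H](O[Si](CC)(CC)CC)[C@@H]1C(=O)O2.O=C2[C@@]1(C)CC=C[C@@H](O[Si](CC)(CC)CC)[C@H]1C(=O)O2
F2 | step 2 | racemic keto acid (free acid of 5 and its mirror image) | OC(=O)[C@]1(C)CC=C[C@H](O[Si](CC)(CC)CC)[C@@H]1C(=O)COCc1ccc(OC)cc1.OC(=O)[C@@]1(C)CC=C[C@@H](O[Si](CC)(CC)CC)[C@H]1C(=O)COCc1ccc(OC)cc1
F3 | step 2 | 1-phenylethanaminium salt of the keto acid of 5 (configuration of the amine not encoded in the SMILES) | CC([NH3+])c1ccccc1.[O-]C(=O)[C@]1(C)CC=C[C@H](O[Si](CC)(CC)CC)[C@@H]1C(=O)COCc1ccc(OC)cc1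
F4 | step 7 | alkynyl lactone; as 7 with 4β-(trimethylsilylethynyl) in place of iodine | O=C2[C@]1(C)C[C@H](O2)[C@@H](C#C[Si](C)(C)C)[C@H](O[Si](CC)(CC)CC)[C@@H]1C(=C)COCc1ccc(OC)cc1
F5 | step 7 | vinyl carbinol; 1α-vinyl, 3α-OH, 4β-(trimethylsilylethynyl) | C=C[C@]1(C)C[C@H](O)[C@@H](C#C[Si](C)(C)C)[C@H](O[Si](CC)(CC)CC)[C@@H]1C(=C)COCc1ccc(OC)cc1
F6 | step 7 | terminal alkyne; 1α-vinyl, 3α-OH, 4β-ethynyl | C=C[C@]1(C)C[C@H](O)[C@@H](C#C)[C@H](O[Si](CC)(CC)CC)[C@@H]1C(=C)COCc1ccc(OC)cc1
F7 | step 9 | β-hydroxy ketone; 14 without the silyl group (5α-OH) | C=C[C@]1(C)CC(=O)[C@@H](C(=C)C(=O)OCc2ccc(OC)cc2)[C@H](O)[C@@H]1C(=C)COCc1ccc(OC)cc1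
F8 | step 9 | anti diol; 3β-OH, 5α-OH | C=C[C@]1(C)C[C@@H](O)[C@@H](C(=C)C(=O)OCc2ccc(OC)cc2)[C@H](O)[C@@H]1C(=C)COCc1ccc(OC)cc1
F9 | step 9 | 21 without the silyl group (5α-OH) | C=C[C@]1(C)C[C@@H](OC(=O)/C(C)=C\COC(C)=O)[C@@H](C(=C)C(=O)OCc2ccc(OC)cc2)[C@H](O)[C@@H]1C(=C)COCc1ccc(OC)cc1
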